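A direct plan would build ring B from an open chain. A polyanion of methyl 3,5-dioxohexanoate would be acylated by methyl benzoate to methyl 3,5,7-trioxo-7-phenylheptanoate A1. Dieckmann-type closure and aromatisation would give 2,4,6-trihydroxybenzophenone A2. Two O-allylations, a double Claisen shift to 3,5-diallyl-2,4,6-trihydroxybenzophenone A3, di-O-methylation to its 4,6-dimethyl ether A4 and cross-metathesis with 2-methyl-2-butene would follow.
Its weakest steps would be:
- the polyanion acylation, which would need a large excess of strong base and risk self-condensation of the chain;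
- the O-allylation/double Claisen pair, with O- versus C-alkylation and ortho versus para shift near 200 °C, followed by a metathesis that adds length but no complexity;
- the di-O-methylation, which would have to stop at two of three hydroxyls on the strength of one hydrogen bond.

The route rests on cutting ring B (C1 benzoyl, C2 OH, C3 prenyl, C4 OMe, C5 prenyl, C6 OMe) at the adjacent pair C1/C2: an aryne with its triple bond at C1–C2, already carrying both methoxy and both prenyl groups, would insert into the C–O bond of benzoic acid, forming the aryl–carbonyl and aryl–oxygen bonds in one operation. The C6 methoxy group beside the triple bond fixes the orientation. The single free hydroxyl is thus delivered by the acid, the methyl ethers come from 1,3-dimethoxybenzene, and the prenyl groups enter intact by aryl–metal allylation, so no polyanion acylation, Claisen shift, partial methylation or metathesis remains.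

Key step: step 6

Remark: the target has no stereocentre and both alkenes end in two methyl groups, so no configuration has to be set; ring A is the phenyl group.

Step 1
Reactants: 1 1,3-dimethoxybenzene; 2 1-bromo-3-methylbut-2-ene (prenyl bromide)
Product: 4 1,3-dimethoxy-2-(3-methylbut-2-en-1-yl)benzene, via aryllithium 3 (not isolated)
Conditions: n-BuLi (1.1 equiv), THF, 0 °C → rt, 2 h; then CuI (10 mol %), 2 (1.2 equiv), −78 °C → rt
Reagents that add atoms: none
Why: Directed ortho-metalation, in which both methoxy groups steer n-BuLi to the carbon between them, followed by copper-catalysed SN2 allylation at the primary carbon of prenyl bromide, places the first prenyl group (future C5 substituent) without any rearrangement.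

Step 2
Reactants: 4 1,3-dimethoxy-2-(3-methylbut-2-en-1-yl)benzene
Product: 6 3,5-dimethoxy-4-(3-methylbut-2-en-1-yl)phenol, via aryl pinacol boronate 5 (not isolated)
Conditions: [Ir(OMe)(cod)]2 (1.5 mol %), 4,4′-di-tert-butyl-2,2′-bipyridine (3 mol %), B2pin2 (0.6 equiv), THF, 80 °C; then aq NaOH, H2O2, 0 °C → rt
Reagents that add atoms: hydrogen peroxide, OO
Why: Sterically governed iridium-catalysed aromatic C–H borylation should attack the only ring C–H without an ortho neighbour (para to the prenyl group), and ipso oxidation of the boronate with alkaline peroxide gives the phenol, the hindered trisubstituted alkene being slow to hydroborate and inert to alkaline H2O2.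

Step 3
Reactants: 6 3,5-dimethoxy-4-(3-methylbut-2-en-1-yl)phenol
Product: 7 3,5-dimethoxy-4-(3-methylbut-2-en-1-yl)phenyl N-(propan-2-yl)carbamate
Conditions: i-PrNCO (1.5 equiv), Et3N (0.2 equiv), CH2Cl2, rt
Reagents that add atoms: isopropyl isocyanate, CC(C)N=C=O
Why: Amine-catalysed addition of the phenol to the isocyanate (carbamoylation) installs an N-monosubstituted carbamate that serves first as metalation director and later as a base-cleavable group.

Step 4
Reactants: 7 3,5-dimethoxy-4-(3-methylbut-2-en-1-yl)phenyl N-(propan-2-yl)carbamate; 2 1-bromo-3-methylbut-2-ene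
Product: 13 3,5-dimethoxy-2,4-bis(3-methylbut-2-en-1-yl)-6-(trimethylsilyl)phenyl N-(propan-2-yl)carbamate, via N-silyl carbamate 8 (not isolated), via first aryllithium 9 (not isolated), via N-silyl arylsilane 10 (not isolated), via second aryllithium 11 (not isolated), via N-silyl diprenyl carbamate 12 (not isolated)
Conditions: TBSOTf (1.1 equiv), TMEDA (1.1 equiv), Et2O, 0 °C → rt; TMEDA (2 equiv), n-BuLi (2.2 equiv), −78 °C, 1 h; Me3SiCl (1.05 equiv), −78 °C → rt, 1 h; n-BuLi (1.2 equiv), −78 °C, 1 h; CuBr·SMe2 (10 mol %), 2 (1.5 equiv), −78 → −20 °C; cold aq NaHSO4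
Reagents that add atoms: chlorotrimethylsilane, C[Si](C)(C)Cl
Why: Two directed ortho-metalations run in one flask on the same in situ N-silylated carbamate, whose oxygen and a neighbouring methoxy group jointly direct n-BuLi first to one of the two equivalent ring C–H positions between them (quenched by C-silylation) and then to the only ring C–H left (quenched by copper-catalysed SN2 allylation at the unhindered CH2 terminus of prenyl bromide), the N-silyl group being kept throughout and removed only on the final acidic work-up, while the cold conditions should hold back the anionic ortho-Fries shift and deprotonation of the remote prenyl CH2.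

Step 5
Reactants: 13 3,5-dimethoxy-2,4-bis(3-methylbut-2-en-1-yl)-6-(trimethylsilyl)phenyl N-(propan-2-yl)carbamate
Product: 15 3,5-dimethoxy-2,4-bis(3-methylbut-2-en-1-yl)-6-(trimethylsilyl)phenyl trifluoromethanesulfonate, via silylphenol 14 (not isolated)
Conditions: Et2NH (1.2 equiv), DBU (1.5 equiv), MeCN, 40 °C; then PhNTf2 (1.5 equiv), 40 °C
Reagents that add atoms: N-phenylbis(trifluoromethanesulfonimide), O=S(=O)(N(c1ccccc1)S(=O)(=O)C(F)(F)F)C(F)(F)F
Why: E1cB cleavage of the N–H carbamate (DBU deprotonates nitrogen, the phenoxide leaves, Et2NH scavenges the isocyanate as a urea) and O-sulfonylation of the phenoxide in the same flask; the medium stays basic, so neither protodesilylation nor acid-induced chroman formation from the ortho-prenyl phenol can occur.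

Step 6
Reactants: 15 3,5-dimethoxy-2,4-bis(3-methylbut-2-en-1-yl)-6-(trimethylsilyl)phenyl trifluoromethanesulfonate; 16 benzoic acid (1.0 equiv)
Product: 18 [2-hydroxy-4,6-dimethoxy-3,5-bis(3-methylbut-2-en-1-yl)phenyl](phenyl)methanone, via aryne 17 (not isolated)
Conditions: CsF (4 equiv), THF, 125 °C (sealed tube), 24 h; aq NH4Cl work-up
Reagents that add atoms: none
Why: Fluoride removes the silyl group of 15 and triflate leaves to give aryne 17; benzoate oxygen adds to the aryne carbon beside the prenyl group, the aryl anion so formed beside the C6 methoxy group attacks the ester carbonyl (four-membered alkoxide), and the ester C–O bond reopens to the ortho-benzoyl phenoxide, protonated on work-up to 18. The closest known reaction type is the insertion of arynes from 2-silylaryl triflates into the C–O bond of carboxylic acids, which gives o-hydroxyaryl ketones under these conditions (CsF, hot THF). No ring stays closed and no stereocentre is formed; the transient four-membered ring arises by 4-exo-trig attack and opens at once. The selectivity needed is the orientation of addition, and the methoxy group next to the triple bond secures it: as in 3-methoxybenzyne, inductive withdrawal makes the remote aryne carbon the electrophilic one and places the charge ortho to OMe, so oxygen ends at C2 and the acyl group at C1. Acyl transfer must also outrun protonation of the aryl anion, which the hot aprotic medium and the caesium carboxylate favour, and the one-carbon tether holds the prenyl alkene out of reach of the in-plane aryne bond, so no intramolecular ene path should compete. The product phenoxide is chelated and flanked by benzoyl and prenyl groups, so it should not arylate further.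

**Compound list**
1 | 1,3-dimethoxybenzene | COc1cccc(OC)c1 | starting material
2 | 1-bromo-3-methylbut-2-ene (prenyl bromide) | CC(C)=CCBr | starting material
3 | (2,6-dimethoxyphenyl)lithium (not isolated) | [Li]c1c(OC)cccc1OC | intermediate
4 | 1,3-dimethoxy-2-(3-methylbut-2-en-1-yl)benzene | COc1cccc(OC)c1CC=C(C)C | intermediate
5 | 2-[3,5-dimethoxy-4-(3-methylbut-2-en-1-yl)phenyl]-4,4,5,5-tetramethyl-1,3,2-dioxaborolane (not isolated) | COc1cc(B2OC(C)(C)C(C)(C)O2)cc(OC)c1CC=C(C)C | intermediate
6 | 3,5-dimethoxy-4-(3-methylbut-2-en-1-yl)phenol | COc1cc(O)cc(OC)c1CC=C(C)C | intermediate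
7 | 3,5-dimethoxy-4-(3-methylbut-2-en-1-yl)phenyl N-(propan-2-yl)carbamate | COc1cc(OC(=O)NC(C)C)cc(OC)c1CC=C(C)C | intermediate
8 | 3,5-dimethoxy-4-(3-methylbut-2-en-1-yl)phenyl N-[tert-butyl(dimethyl)silyl]-N-(propan-2-yl)carbamate (not isolated) | COc1cc(OC(=O)N(C(C)C)[Si](C)(C)C(C)(C)C)cc(OC)c1CC=C(C)C | intermediate
9 | 2-lithio derivative of 8, lithium on the ring carbon between the carbamate oxygen and a methoxy group (not isolated) | COc1cc(OC(=O)N(C(C)C)[Si](C)(C)C(C)(C)C)c([Li])c(OC)c1CC=C(C)C | intermediate
10 | 3,5-dimethoxy-4-(3-methylbut-2-en-1-yl)-2-(trimethylsilyl)phenyl N-[tert-butyl(dimethyl)silyl]-N-(propan-2-yl)carbamate (not isolated) | COc1cc(OC(=O)N(C(C)C)[Si](C)(C)C(C)(C)C)c([Si](C)(C)C)c(OC)c1CC=C(C)C | intermediate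
11 | 6-lithio derivative of 10, lithium on the last ring C–H carbon (not isolated) | COc1c([Li])c(OC(=O)N(C(C)C)[Si](C)(C)C(C)(C)C)c([Si](C)(C)C)c(OC)c1CC=C(C)C | intermediate
12 | 3,5-dimethoxy-2,4-bis(3-methylbut-2-en-1-yl)-6-(trimethylsilyl)phenyl N-[tert-butyl(dimethyl)silyl]-N-(propan-2-yl)carbamate (not isolated) | COc1c(CC=C(C)C)c(OC(=O)N(C(C)C)[Si](C)(C)C(C)(C)C)c([Si](C)(C)C)c(OC)c1CC=C(C)C | intermediate
13 | 3,5-dimethoxy-2,4-bis(3-methylbut-2-en-1-yl)-6-(trimethylsilyl)phenyl N-(propan-2-yl)carbamate | COc1c(CC=C(C)C)c(OC(=O)NC(C)C)c([Si](C)(C)C)c(OC)c1CC=C(C)C | intermediate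
14 | 3,5-dimethoxy-2,4-bis(3-methylbut-2-en-1-yl)-6-(trimethylsilyl)phenol (as its DBU salt, not isolated) | COc1c(CC=C(C)C)c(O)c([Si](C)(C)C)c(OC)c1CC=C(C)C | intermediate
15 | 3,5-dimethoxy-2,4-bis(3-methylbut-2-en-1-yl)-6-(trimethylsilyl)phenyl trifluoromethanesulfonate | COc1c(CC=C(C)C)c(OS(=O)(=O)C(F)(F)F)c([Si](C)(C)C)c(OC)c1CC=C(C)C | intermediate
16 | benzoic acid | OC(=O)c1ccccc1 | starting material
17 | 3,5-dimethoxy-4,6-bis(3-methylbut-2-en-1-yl)benzyne (1,2-didehydrobenzene; not isolated) | COC1=C(CC=C(C)C)C(OC)=C(CC=C(C)C)C#C1 | intermediate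
18 | [2-hydroxy-4,6-dimethoxy-3,5-bis(3-methylbut-2-en-1-yl)phenyl](phenyl)methanone | COc1c(CC=C(C)C)c(O)c(C(=O)c2ccccc2)c(OC)c1CC=C(C)C | target

Total step count: 6. Longest linear sequence: 6 steps (1 → 18).

Steps most likely to fail:

1. Step 6. The aryl anion could be protonated before it reaches the carbonyl group, giving simple O-arylation of the acid. Addition could also occur with the reverse orientation, or the aryne could be consumed by ene reaction with alkenes of a second molecule. Fallback, setting out from 7: N-silylation (TBSOTf/TMEDA), lithiation (n-BuLi/TMEDA, −78 °C) and copper-catalysed allylation with 2, with the chlorosilane quench left out, would give 3,5-dimethoxy-2,4-bis(3-methylbut-2-en-1-yl)phenyl N-(propan-2-yl)carbamate F1 after acidic work-up. A second directed ortho-metalation at the remaining ring C–H (TBSOTf/TMEDA; n-BuLi/TMEDA, −78 °C) and quench with N-methoxy-N-methylbenzamide would give 2-benzoyl-3,5-dimethoxy-4,6-bis(3-methylbut-2-en-1-yl)phenyl N-(propan-2-yl)carbamate F2. Et2NH/DBU in MeCN at 40 °C would then cleave the carbamate and come back to the route at 18.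

2. Step 4. Chlorosilane left over from the first quench could silylate the second aryllithium, the carbamoyl group could migrate to carbon (anionic ortho-Fries) while the allylation is still slow, the electrophile could be attacked at its tertiary terminus, or the base could deprotonate a benzylic–allylic CH2. Fallback, setting out from 7: the silylation half would be run alone (TBSOTf/TMEDA; n-BuLi/TMEDA, −78 °C; excess Me3SiCl; aq NaHSO4) and 3,5-dimethoxy-4-(3-methylbut-2-en-1-yl)-2-(trimethylsilyl)phenyl N-(propan-2-yl)carbamate F3 isolated, so that no chlorosilane reaches the second metalation. After renewed N-silylation of F3 (back to 10) and lithiation to 11, a quench at −78 °C with 1,2-diiodoethane and acidic work-up would give 2-iodo-3,5-dimethoxy-4-(3-methylbut-2-en-1-yl)-6-(trimethylsilyl)phenyl N-(propan-2-yl)carbamate F4, a fast halogenation that needs no warming. A linear-selective Negishi coupling of F4 with (3-methylbut-2-en-1-yl)zinc bromide F5 (2.5 equiv, from 2 and zinc dust, LiCl, THF), using Pd(OAc)2 and the biaryl dialkylphosphine CPhos in THF at rt, would form the aryl–CH2 bond and come back to the route at 13.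

3. Step 2. The B–H species formed during borylation could hydroborate or isomerise the prenyl alkene under iridium catalysis, or borylation could stray to a C–H ortho to methoxy. Fallback, setting out from 1, with oxygenation before prenylation: 1 itself would be borylated at C5 under the conditions of step 2 (no alkene present) to 2-(3,5-dimethoxyphenyl)-4,4,5,5-tetramethyl-1,3,2-dioxaborolane F6 and oxidised to 3,5-dimethoxyphenol F7 (also an article of commerce). TIPSCl/imidazole would give (3,5-dimethoxyphenoxy)tri(propan-2-yl)silane F8, whose bulky, poorly coordinating silyloxy group leaves the C–H between the two methoxy groups as the site of lithiation (n-BuLi, THF, 0 °C). Allylation with 2 would give [3,5-dimethoxy-4-(3-methylbut-2-en-1-yl)phenoxy]tri(propan-2-yl)silane F9, and Bu4NF in THF would come back to the route at 6.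

Further compounds
F1 | step 6 | 3,5-dimethoxy-2,4-bis(3-methylbut-2-en-1-yl)phenyl N-(propan-2-yl)carbamate | COc1cc(OC(=O)NC(C)C)c(CC=C(C)C)c(OC)c1CC=C(C)C
F2 | step 6 | 2-benzoyl-3,5-dimethoxy-4,6-bis(3-methylbut-2-en-1-yl)phenyl N-(propan-2-yl)carbamate | COc1c(CC=C(C)C)c(OC(=O)NC(C)C)c(C(=O)c2ccccc2)c(OC)c1CC=C(C)C
F3 | step 4 | 3,5-dimethoxy-4-(3-methylbut-2-en-1-yl)-2-(trimethylsilyl)phenyl N-(propan-2-yl)carbamate | COc1cc(OC(=O)NC(C)C)c([Si](C)(C)C)c(OC)c1CC=C(C)C
F4 | step 4 | 2-iodo-3,5-dimethoxy-4-(3-methylbut-2-en-1-yl)-6-(trimethylsilyl)phenyl N-(propan-2-yl)carbamate | COc1c(I)c(OC(=O)NC(C)C)c([Si](C)(C)C)c(OC)c1CC=C(C)C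
F5 | step 4 | (3-methylbut-2-en-1-yl)zinc bromide | CC(C)=CC[Zn]Br
F6 | step 2 | 2-(3,5-dimethoxyphenyl)-4,4,5,5-tetramethyl-1,3,2-dioxaborolane | COc1cc(B2OC(C)(C)C(C)(C)O2)cc(OC)c1
F7 | step 2 | 3,5-dimethoxyphenol | COc1cc(O)cc(OC)c1
F8 | step 2 | (3,5-dimethoxyphenoxy)tri(propan-2-yl)silane | COc1cc(O[Si](C(C)C)(C(C)C)C(C)C)cc(OC)c1
F9 | step 2 | [3,5-dimethoxy-4-(3-methylbut-2-en-1-yl)phenoxy]tri(propan-2-yl)silane | COc1cc(O[Si](C(C)C)(C(C)C)C(C)C)cc(OC)c1CC=C(C)C
A1 | direct plan | methyl 3,5,7-trioxo-7-phenylheptanoate | COC(=O)CC(=O)CC(=O)CC(=O)c1ccccc1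
A2 | direct plan | (2,4,6-trihydroxyphenyl)(phenyl)methanone | O=C(c1ccccc1)c1c(O)cc(O)cc1O
A3 | direct plan | (3,5-diallyl-2,4,6-trihydroxyphenyl)(phenyl)methanone | C=CCc1c(O)c(CC=C)c(O)c(C(=O)c2ccccc2)c1O
A4 | direct plan | (3,5-diallyl-2-hydroxy-4,6-dimethoxyphenyl)(phenyl)methanone | COc1c(CC=C)c(O)c(C(=O)c2ccccc2)c(OC)c1CC=C
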